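**The bench rule.** A bench chemist here would watch one number, the isomer share: c of isomer of the product over the sum of c of isomer and c of target. You can treat it as a first-order lag, solved at both ends and then joined.

| flask | starting material | remark | time |
|---|---|---|---|
| ochre | 0.15 M | run made earlier |  |
| blue | 0.22 M | run made earlier |  |
| flask | 0.30 M |  | 25 min |

- ochre (time / min: isomer of the product / %, target / %): 2.50: 6, 54; 5.00: 12, 62; 8.00: 19, 59; 15.0: 31, 54; 30.0: 35, 47
- blue (time / min: isomer of the product / %, target / %): 6.00: 15, 56; 12.0: 25, 57; 20.0: 31, 51; 25.0: 31, 50; 30.0: 35, 50

(readings scatter by 2 percentage points)

* share of isomer of the product in isomer of the product plus target at 1.2 s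
* share of isomer of the product in isomer of the product plus target at 25 min

- the earlier runs were read with a standard deviation of 2 percentage points

**Late end.** Pooled, the ochre and blue readings at 30.0 min give a share of 41.9%. Take this as the end value of the lag, the late side of kinetic against thermodynamic control.

**Time constant.** Ochre at 8.00 min reads a share of 24.4%. That gives 9.19 min, the share time constant. My reckoning for the flask at 25 min is then 39.2%. The flask's charge is twice ochre's, so you are assuming the charge stays out of the lag.

**The border.** A reading's scatter on the first ochre total is worth 3.33% of share. The lag stays below that until about 0.731 min, and 1.2 s is 0.0274 of this time. The lag gives 0.0911% at 1.2 s, below the floor, so I commit to a bracket between the two.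

**The forecast.** It says 1% at 1.2 s and 40% at 25 min, and its early value lies above my lag value and below the floor, so inside my bracket. Its words for that end are “unless there is a small direct branch”.

**The result.** The flask gives 1.34% at 1.2 s, above the lag value and below the floor. At 25 min it gives 39.0%, against my 39.2%.

    starting material ⇌ target (K = 4.57, k = 0.0105 s⁻¹)
    starting material ⇌ isomer of the product (K = 3.10, k = 1.36 × 10⁻⁴ s⁻¹)
    target ⇌ isomer of the product (k = 0.00102 s⁻¹)
    starting material ⇌ dormant form (K = 0.400, k = 0.00386 s⁻¹)

**The neighbour.** The neighbour flask is charged with 0.075 M, a quarter of the flask's charge. The time constant 9.19 min was read with no term in the charge, so the same reckoning again gives 39.2%. The neighbour gives 1.34% at 1.2 s and 39.0% at 25 min.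

(The data were computed for substances that don't exist.)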